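The south-west and south runs were what I had: the same c(starting material), with c(target) at the start differing by ten times.

| flask | starting material | target | remark | time |
|---|---|---|---|---|
| south-west | 2 M | 0.020 M | run made earlier |  |
| south | 2 M | 0.19 M | run made earlier |  |
| red | 2.0 M | 0.0300 M |  | 15 h |
| violet | 2.0 M | 0.100 M |  | 15 h |
| green | 2.0 M | 0.300 M |  | 15 h |

| run | time / h | target / % | isomer of the product / % | side product / % |
|---|---|---|---|---|
| south-west | 2.00 | 38.7 | 0.2 | 1.1 |
| south-west | 4.00 | 88.7 | 2.7 | 8.2 |
| south-west | 6.00 | 87.0 | 4.4 | 6.8 |
| south-west | 8.00 | 86.8 | 7.3 | 9.5 |
| south | 2.00 | 89.5 | 2.4 | 9.2 |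
| south | 4.00 | 97.5 | 1.7 | 10.1 |
| south | 6.00 | 94.9 | 5.8 | 8.3 |
| south | 8.00 | 92.2 | 8.7 | 10.0 |

(each reading ± 1 percentage point)

1. share of target in all that became target or isomer of the product or side product for red, violet, green, in this order
2. how the row runs (falls, then rises / rises all the way / rises, then falls / falls all the way / hardly changes)

- a species is counted by the starting material in it: one side product counts as two
- what may be going on: starting material -> target; starting material + target -> side product; starting material + target -> 2 target; target <-> isomer of the product
- "hardly changes" means that all values lie within two and a half points (for a concentration: within two and a half percent of the largest)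

The readings seemed at odds. At 2.00 h, target stood at 38.7% in south-west and 89.5% in south, yet at 8.00 h side product stood at 9.5% and 10.0%. But if side product and new target both form from starting material plus target, c(target) cancels from their ratio, so the seed changes the timing and not the split. I therefore froze side product at 8.82%, the mean of the late readings.

Isomer kept growing. In south it rose from 2.4% at 2.00 h to 8.7% at 8.00 h, when target plus isomer read 101%. That gave 0.0104 h⁻¹, my isomer clock: the fraction of target plus isomer turning into isomer per hour.

A larger seed dilutes the frozen side product but starts the clock earlier. My own guess from the two runs was that the clock starts at 2.00 h in red and at 1.00 h in green. That gives ages of 13.0 h for red and 14.0 h for green, and with them I reckoned shares of 79.0% for red and 78.9% for green.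

The forecast gave 77.3%, 77% and 77%, a row that hardly changes, on the ground that “The larger seed gives a bigger pool but also earlier, proportionally similar isomerisation”. It took 0.013 per hour for the isomer step where I took 0.0104 h⁻¹.

The flasks gave 78.7%, 78.4% and 78.5%: the row hardly changes.

    starting material → target (k = 8.07 × 10⁻⁵ min⁻¹)
    starting material + target → side product (k = 7.62 × 10⁻⁴ L mol⁻¹ min⁻¹)
    starting material + target → 2 target (k = 0.0172 L mol⁻¹ min⁻¹)
    target ⇌ isomer of the product (K = 8.80, k = 1.98 × 10⁻⁴ min⁻¹)

Run from 7.50 h, the clock takes red's isomer from 5.87% to 12.7%, and the flask holds 13.2% at 15.0 h. For green it gives 15.7%, and the flask holds 16.3%. In red at 2.00 h, the half-life of target by the forward isomer step alone, 58 h, is longer than the 15 h asked. Red holds 79.9% target at 15.0 h, against 21.3% at 150 h.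

(All runs come from a simulation with constants of no real substance.)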